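**Plan**
1. Retrosynthesis: the C11–C12 bond is cut first (sulfone alkylation, then removal of sulfur), giving a ring A/B C15 hydroxy sulfone and a ring E C15 allylic bromide. Ring B is then opened at C8–C9 (ketyl–olefin closure) to a ring A keto vinyl sulfone, and C9–C10 is cut ([2,3]-Wittig shift) back to a cyclohexenol made from α-ionone.
2. Enabling feature (drimane numbering): C8 is a tertiary carbinol (CH3, OH) and its ring B neighbour C9 carries the chain CH2 (C11). C8 is therefore a ketyl carbon and C9 the β-carbon of a C9=C11 vinyl sulfone attached to a finished ring A.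
3. Forward: ring A comes intact from (S)-α-ionone; C10 is made quaternary, the vinyl sulfone is attached, and SmI2 closes ring B. Ring E comes from the same ketal 4 by moving the ring alkene to the exocyclic position and extending the ketone to an (E)-allylic bromide. The halves are joined at C11–C12 and the sulfone is removed.
4. Stereochemistry: C5 and the ring E centre both come from resolved (S)-α-ionone. C10 comes from suprafacial Still–Wittig transfer from the trans C2 alcohol, itself set by equatorial hydride delivery. C8 and C9 are set in the chair transition state of the ring B closure, and the C13=C14 (E) geometry by a Horner–Wadsworth–Emmons reaction.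

Key step: step 12

Remark on numbering: drimane numbering is used for all ring A/B compounds (ring A = C1–C5 and C10; C6, C7, C8 and the C8 methyl = the butanone chain; C9 and C11 = the two carbons attached at C10).
Assumption: the enantiomers of α-ionone are taken to be separable on a preparative polysaccharide chiral stationary phase; only the (S)-enantiomer is used, and both halves of the target draw on it.

**Step 1**
Reactants: 1 (±)-α-ionone
Product: 2 (S)-α-ionone
Conditions: preparative HPLC, cellulose tris(3,5-dimethylphenylcarbamate) phase, hexane/i-PrOH, rt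
Reagents that add atoms: none
Why: Resolution by chromatography on a chiral stationary phase separates the enantiomers under neutral conditions, so the doubly allylic ring C–H that carries the stereocentre (the future C5 and the future ring E centre) never meets the acid or base that would move the ring alkene into conjugation.

**Step 2**
Reactants: 2 (S)-α-ionone
Product: 3 (S)-dihydro-α-ionone
Conditions: [(Ph3P)CuH]6 (2 mol %), (EtO)2MeSiH, t-BuOH, toluene, rt
Reagents that add atoms: none
Why: Copper hydride conjugate reduction should deliver hydride only to the β-carbon of the enone, leaving the trisubstituted ring alkene and the adjacent stereocentre untouched.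

**Step 3**
Reactants: 3 (S)-dihydro-α-ionone
Product: 4 dihydro-α-ionone ethylene ketal
Conditions: ethylene glycol, PPTS, benzene, reflux (Dean–Stark)
Reagents that add atoms: ethylene glycol, OCCO
Why: Acid-catalysed ketalization with azeotropic removal of water masks the methyl ketone (the future C8) against the hydride, alkoxide and organolithium steps that follow, and the weak acid PPTS should not isomerise the ring alkene.

**Step 4**
Reactants: 4 dihydro-α-ionone ethylene ketal
Product: 5 C2 enone ketal
Conditions: Rh2(cap)4 (cap = caprolactamate, 1 mol %), t-BuOOH (70 % aq), K2CO3, CH2Cl2, rt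
Reagents that add atoms: tert-butyl hydroperoxide, CC(C)(C)OO
Why: Radical allylic oxidation by the tert-butylperoxyl chain attacks the only unhindered secondary allylic CH2 (C2) and carries it to the conjugated enone, the position at which α-ionone derivatives are known to be oxidised.

**Step 5**
Reactants: 5 C2 enone ketal
Product: 6 trans C2 allylic alcohol
Conditions: LiBH(s-Bu)3, THF, −78 °C; then NaOH, H2O2
Reagents that add atoms: none
Why: 1,2-Reduction of the β,β-disubstituted enone by a bulky trialkylborohydride should take the equatorial trajectory at C2, away from the axial C4 methyl, and with the C5 side chain pseudoaxial (which avoids allylic strain with the C10 methyl) this places the new hydroxyl pseudoaxial and trans to the side chain (2S).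

**Step 6**
Reactants: 6 trans C2 allylic alcohol; 7 tributyl(iodomethyl)stannane
Product: 8 stannylmethyl ether
Conditions: KH, THF, 0 °C; then 7, rt
Reagents that add atoms: none
Why: Williamson etherification of the potassium alkoxide with the reactive α-stannyl iodide gives the ether with the carbinol configuration unchanged.

**Step 7**
Reactants: 8 stannylmethyl ether
Product: 10 C10 hydroxymethyl cyclohexene ketal, via lithiomethyl ether 9 (not isolated)
Conditions: n-BuLi, THF, −78 → −20 °C
Reagents that add atoms: none
Why: Tin–lithium exchange followed by the Still–Wittig [2,3]-sigmatropic rearrangement transfers the CH2O unit suprafacially from the pseudoaxial C2 oxygen to the same face of C10, so C9 is installed trans to the C5 side chain and the C10 methyl cis to it, while the alkene moves to C1=C2.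

**Step 8**
Reactants: 10 C10 hydroxymethyl cyclohexene ketal
Product: 11 saturated primary alcohol
Conditions: H2 (1 atm), Pd/C (10 %), EtOAc, rt
Reagents that add atoms: none
Why: Heterogeneous hydrogenation saturates the cis-disubstituted C1=C2 alkene, which creates no stereocentre, and leaves the ketal and the alcohol intact.

**Step 9**
Reactants: 11 saturated primary alcohol
Product: 12 C9 aldehyde
Conditions: Pr4N[RuO4] (5 mol %), NMO, 4 Å MS, CH2Cl2, rt
Reagents that add atoms: none
Why: Ley–Griffith oxidation stops at the aldehyde, which has no α-hydrogen and so can neither enolise nor epimerise.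

**Step 10**
Reactants: 12 C9 aldehyde; 13 diethyl (phenylsulfonylmethyl)phosphonate
Product: 14 vinyl sulfone ketal
Conditions: NaH, THF, 0 °C → rt
Reagents that add atoms: none
Why: Horner–Wadsworth–Emmons olefination with the sulfonyl-stabilised phosphonate anion should give the (E)-vinyl sulfone even on this hindered neopentyl aldehyde.

**Step 11**
Reactants: 14 vinyl sulfone ketal
Product: 15 ring A keto vinyl sulfone
Conditions: 1 M HCl, THF, rt
Reagents that add atoms: water, O
Why: Acid hydrolysis of the dioxolane releases the methyl ketone, and the vinyl sulfone and the quaternary centre are inert to dilute acid.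

**Step 12**
Reactants: 15 ring A keto vinyl sulfone
Product: 16 8α-hydroxy-11-(phenylsulfonyl)drimane
Conditions: SmI2 (2.5 equiv), HMPA, t-BuOH, THF, −78 °C
Reagents that add atoms: none
Why: SmI2–HMPA reduces the methyl ketone to a samarium-bound ketyl at C8, which adds to C9, the β-carbon of the vinyl sulfone; a second electron then reduces the α-sulfonyl radical at C11 and t-BuOH protonates the carbanion. The closest known reaction type is the SmI2-mediated ketyl–olefin cyclization of ketones onto acrylates and vinyl sulfones. Ring B closes in the 6-exo-trig mode through a chair transition state fused to the existing ring A, whose C5 and C10 already hold the two ring-fusion bonds trans, so only the trans-decalin can form. C9 is controlled by the vinyl sulfone taking the equatorial position on the forming chair (C11 β, H-9 axial), and C8 by the bulky HMPA-solvated trivalent samarium alkoxide taking the equatorial position anti to the electron-poor alkene, which leaves the C8 methyl axial (8α-OH). The step needs this facial selectivity at C8 in spite of the developing 1,3-diaxial contact between the C8 and C10 methyls, and it needs ketyl addition to outpace electron transfer to the vinyl sulfone and cleavage of the product C–S bond; the size of the alkoxide, the early transition state, the low temperature and a limited charge of SmI2 are what should secure both.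

**Step 13**
Reactants: 4 dihydro-α-ionone ethylene ketal
Product: 17 ring epoxide
Conditions: mCPBA, NaHCO3, CH2Cl2, 0 °C
Reagents that add atoms: 3-chloroperbenzoic acid, OOC(=O)c1cccc(Cl)c1
Why: Prilezhaev epoxidation oxidises the electron-rich trisubstituted alkene, and both epoxide diastereomers can be carried on because the two new centres are erased in steps 14 and 16.

**Step 14**
Reactants: 17 ring epoxide
Product: 18 exocyclic allylic alcohol
Conditions: Et2Al(TMP) (from 2,2,6,6-tetramethylpiperidine, n-BuLi, Et2AlCl), toluene, 0 °C
Reagents that add atoms: none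
Why: The aluminium amide isomerisation of an epoxide to an allylic alcohol removes a proton from the least hindered β-position, the methyl group, through a syn cyclic transition state, which should give the exocyclic methylene and leave the ring stereocentre untouched.

**Step 15**
Reactants: 18 exocyclic allylic alcohol
Product: 19 allylic acetate
Conditions: Ac2O, pyridine, DMAP (cat), CH2Cl2, rt
Reagents that add atoms: acetic anhydride, CC(=O)OC(C)=O
Why: DMAP-catalysed acylation turns the secondary allylic alcohol into a leaving group for palladium.

**Step 16**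
Reactants: 19 allylic acetate
Product: 20 γ-dihydroionone ethylene ketal
Conditions: Pd(OAc)2 (5 mol %), PBu3 (20 mol %), HCO2NH4, dioxane, 100 °C
Reagents that add atoms: none
Why: Palladium-catalysed formate hydrogenolysis of the allylic acetate delivers hydride from the π-allylpalladium formate to the more substituted allyl terminus (the ring CH), which removes the oxygen and should keep the alkene exocyclic.

**Step 17**
Reactants: 20 γ-dihydroionone ethylene ketal
Product: 21 (S)-γ-dihydroionone
Conditions: AcOH–H2O–THF (3:1:1), 40 °C
Reagents that add atoms: water, O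
Why: Hydrolysis of the dioxolane in weak aqueous acid frees the ketone under conditions too mild to protonate the exocyclic alkene.

**Step 18**
Reactants: 21 (S)-γ-dihydroionone; 22 triethyl phosphonoacetate
Product: 23 (E)-enoate
Conditions: NaH, THF, 0 °C → rt; chromatographic removal of the (Z)-isomer
Reagents that add atoms: none
Why: The Horner–Wadsworth–Emmons reaction of the methyl ketone should favour the (E)-enoate, with the ester trans to the larger CH2 chain, and the ring stereocentre lies γ to the carbonyl and cannot epimerise.

**Step 19**
Reactants: 23 (E)-enoate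
Product: 24 (E)-allylic alcohol
Conditions: i-Bu2AlH, CH2Cl2, −78 °C
Reagents that add atoms: none
Why: 1,2-Reduction of the enoate by the aluminium hydride gives the allylic alcohol without touching either alkene.

**Step 20**
Reactants: 24 (E)-allylic alcohol
Product: 25 (E)-allylic bromide
Conditions: CBr4, PPh3, CH2Cl2, 0 °C
Reagents that add atoms: carbon tetrabromide, BrC(Br)(Br)Br
Why: The Appel reaction converts the primary allylic alcohol into the bromide under neutral conditions, without allylic transposition and without acid that could isomerise the exocyclic alkene.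

**Step 21**
Reactants: 16 8α-hydroxy-11-(phenylsulfonyl)drimane; 25 (E)-allylic bromide
Product: 26 11-(phenylsulfonyl)ambrein
Conditions: n-BuLi (2.2 equiv), THF–HMPA, −78 °C; then 25, −78 → −20 °C
Reagents that add atoms: none
Why: Double deprotonation gives the alkoxide α-sulfonyl carbanion, whose carbon end should be alkylated by the primary allylic bromide in an SN2 reaction that forms C11–C12, and the unselective new C11 centre is erased in step 22.

**Step 22**
Reactants: 26 11-(phenylsulfonyl)ambrein
Product: 27 ambrein
Conditions: 6 % Na(Hg), Na2HPO4, MeOH–THF, −20 °C → rt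
Reagents that add atoms: none
Why: Reductive desulfonylation by electron transfer cleaves the C11–S bond and protonates C11, and because the sulfone is homoallylic and not allylic the C13=C14 alkene cannot shift, while the exocyclic alkene and the tertiary alcohol are not reduced.

**Compound list**
1 | (±)-α-ionone, (E)-4-(2,6,6-trimethylcyclohex-2-en-1-yl)but-3-en-2-one, racemate | CC1=CCCC(C)(C)C1/C=C/C(C)=O | starting material
2 | (S)-α-ionone | CC1=CCCC(C)(C)[C@@H]1/C=C/C(C)=O | intermediate
3 | (S)-dihydro-α-ionone, 4-[(1S)-2,6,6-trimethylcyclohex-2-en-1-yl]butan-2-one | CC1=CCCC(C)(C)[C@@H]1CCC(C)=O | intermediate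
4 | 2-methyl-2-{2-[(1S)-2,6,6-trimethylcyclohex-2-en-1-yl]ethyl}-1,3-dioxolane | CC1=CCCC(C)(C)[C@@H]1CCC1(C)OCCO1 | intermediate
5 | (4S)-3,5,5-trimethyl-4-[2-(2-methyl-1,3-dioxolan-2-yl)ethyl]cyclohex-2-en-1-one (C2 ketone, C1=C10 alkene) | CC1=CC(=O)CC(C)(C)[C@@H]1CCC1(C)OCCO1 | intermediate
6 | (1S,4S)-3,5,5-trimethyl-4-[2-(2-methyl-1,3-dioxolan-2-yl)ethyl]cyclohex-2-en-1-ol, hydroxyl trans to the side chain | CC1=C[C@@H](O)CC(C)(C)[C@@H]1CCC1(C)OCCO1 | intermediate
7 | tributyl(iodomethyl)stannane | CCCC[Sn](CCCC)(CCCC)CI | starting material
8 | (tributylstannyl)methyl ether of 6 | CC1=C[C@@H](OC[Sn](CCCC)(CCCC)CCCC)CC(C)(C)[C@@H]1CCC1(C)OCCO1 | intermediate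
9 | lithiomethyl ether of 6 (tin exchanged for lithium; not isolated) | CC1=C[C@@H](OC[Li])CC(C)(C)[C@@H]1CCC1(C)OCCO1 | intermediate
10 | [(1S,6S)-1,5,5-trimethyl-6-[2-(2-methyl-1,3-dioxolan-2-yl)ethyl]cyclohex-2-en-1-yl]methanol, CH2OH (C9) trans to the side chain, ring methyl cis | OC[C@@]1(C)C=CCC(C)(C)[C@@H]1CCC1(C)OCCO1 | intermediate
11 | [(1S,2S)-1,3,3-trimethyl-2-[2-(2-methyl-1,3-dioxolan-2-yl)ethyl]cyclohexyl]methanol | OC[C@@]1(C)CCCC(C)(C)[C@@H]1CCC1(C)OCCO1 | intermediate
12 | (1S,2S)-1,3,3-trimethyl-2-[2-(2-methyl-1,3-dioxolan-2-yl)ethyl]cyclohexane-1-carbaldehyde | O=C[C@@]1(C)CCCC(C)(C)[C@@H]1CCC1(C)OCCO1 | intermediate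
13 | diethyl (phenylsulfonylmethyl)phosphonate | CCOP(=O)(CS(=O)(=O)c1ccccc1)OCC | starting material
14 | 2-methyl-2-{2-[(1S,2S)-2,6,6-trimethyl-2-[(E)-2-(phenylsulfonyl)ethenyl]cyclohexyl]ethyl}-1,3-dioxolane | O=S(=O)(c1ccccc1)/C=C/[C@@]1(C)CCCC(C)(C)[C@@H]1CCC1(C)OCCO1 | intermediate
15 | 4-{(1S,2S)-2,6,6-trimethyl-2-[(E)-2-(phenylsulfonyl)ethenyl]cyclohexyl}butan-2-one (ring A keto vinyl sulfone) | O=S(=O)(c1ccccc1)/C=C/[C@@]1(C)CCCC(C)(C)[C@@H]1CCC(C)=O | intermediate
16 | (5S,8R,9R,10S)-11-(phenylsulfonyl)driman-8-ol (8α-OH equatorial, 8β-methyl axial, 9β-CH2SO2Ph, trans-decalin) | O=S(=O)(c1ccccc1)C[C@@H]1[C@@]2(C)CCCC(C)(C)[C@@H]2CC[C@@]1(C)O | intermediate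
17 | 2-methyl-2-{2-[(2S)-1,3,3-trimethyl-7-oxabicyclo[4.1.0]heptan-2-yl]ethyl}-1,3-dioxolane, both epoxide diastereomers | CC12OC1CCC(C)(C)[C@@H]2CCC1(C)OCCO1 | intermediate
18 | (3S)-4,4-dimethyl-2-methylidene-3-[2-(2-methyl-1,3-dioxolan-2-yl)ethyl]cyclohexan-1-ol, both carbinol epimers | C=C1C(O)CCC(C)(C)[C@@H]1CCC1(C)OCCO1 | intermediate
19 | acetate of 18 | C=C1C(OC(C)=O)CCC(C)(C)[C@@H]1CCC1(C)OCCO1 | intermediate
20 | 2-{2-[(1S)-2,2-dimethyl-6-methylidenecyclohexyl]ethyl}-2-methyl-1,3-dioxolane | C=C1CCCC(C)(C)[C@@H]1CCC1(C)OCCO1 | intermediate
21 | (S)-γ-dihydroionone, 4-[(1S)-2,2-dimethyl-6-methylidenecyclohexyl]butan-2-one | C=C1CCCC(C)(C)[C@@H]1CCC(C)=O | intermediate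
22 | triethyl phosphonoacetate | CCOC(=O)CP(=O)(OCC)OCC | starting material
23 | ethyl (2E)-5-[(1S)-2,2-dimethyl-6-methylidenecyclohexyl]-3-methylpent-2-enoate | C=C1CCCC(C)(C)[C@@H]1CC/C(C)=C/C(=O)OCC | intermediate
24 | (2E)-5-[(1S)-2,2-dimethyl-6-methylidenecyclohexyl]-3-methylpent-2-en-1-ol | C=C1CCCC(C)(C)[C@@H]1CC/C(C)=C/CO | intermediate
25 | (2S)-2-[(3E)-5-bromo-3-methylpent-3-en-1-yl]-1,1-dimethyl-3-methylidenecyclohexane | C=C1CCCC(C)(C)[C@@H]1CC/C(C)=C/CBr | intermediate
26 | 11-(phenylsulfonyl)ambrein, mixture of C11 epimers | C=C1CCCC(C)(C)[C@@H]1CC/C(C)=C/CC([C@@H]1[C@@]2(C)CCCC(C)(C)[C@@H]2CC[C@@]1(C)O)S(=O)(=O)c1ccccc1 | intermediate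
27 | ambrein | C=C1CCCC(C)(C)[C@@H]1CC/C(C)=C/CC[C@@H]1[C@@]2(C)CCCC(C)(C)[C@@H]2CC[C@@]1(C)O | target

**Step count**
Total: 22 steps. Longest linear sequence: 14 steps (steps 1–12, 21 and 22). The ring E branch (steps 13–20) leaves the main line at ketal 4.

**The three steps most likely to fail**

Step 12 (ring B closure). Facial control at C8 may be lost if the developing 1,3-diaxial methyl–methyl contact pushes the samarium alkoxide into the axial position. Electron transfer to the vinyl sulfone, or reductive cleavage of the product C–S bond, may also compete with ketyl addition. The fallback sets out from 15 and returns at 16, and makes the same C8–C9 bond without a strong reductant. Kinetic enolisation of 15 with in situ silylation (LiHMDS, Et3SiCl, THF, −78 °C) should give the triethylsilyl enol ether F1. Fe(acac)3 and PhSiH3 in EtOH–ethylene glycol at 60 °C then start a hydrogen-atom-transfer Giese cyclization: the iron hydride gives the C8 α-silyloxy radical, which adds 6-exo to C9 of the vinyl sulfone to give the 8α-triethylsilyl ether F2. The size of the silyl group is a second, adjustable handle on the equatorial preference at C8. HF·pyridine in THF removes the silyl group and gives 16.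

Step 7 (Still–Wittig shift). The rearrangement has to build a quaternary carbon flanked by a tertiary carbon and facing an axial methyl. A [1,2]-shift, or simple protonation of the carbanion, may take over. The fallback sets out from 6, replaces steps 6 and 7, and returns at 10. Heating 6 with N,N-dimethylformamide dimethyl acetal in xylene at 140 °C forms the allyloxy(dimethylamino)carbene. This undergoes the same suprafacial [2,3]-shift (Büchi rearrangement) under neutral, non-organometallic conditions to give the β,γ-unsaturated N,N-dimethylamide F3, with the carboxamide carbon (C9) on C10. LiEt3BH in THF (0 °C → rt) reduces the amide to the primary alcohol 10.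

Step 21 (fragment union). C-alkylation of the β-branched carbanion next to a lithium alkoxide may be slow. Proton transfer, elimination of the allylic bromide or SN2′ attack may then compete. The fallback joins the halves before ring B is closed; it sets out from 14 and returns at 26. The vinyl sulfone 14 has no γ-hydrogen, so MeLi (THF, −95 °C) should lithiate it at the α-carbon (C11). Alkylation with 25 gives the α-substituted vinyl sulfone ketal F4, with retention of the alkene geometry. AcOH–H2O–THF removes the ketal to give the keto vinyl sulfone F5. SmI2, HMPA and t-BuOH at −78 °C then close ring B as in step 12, since the acceptor carbon C9 is unchanged, and give 26 directly.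

**Further compounds**
F1 | step 12 | triethylsilyl enol ether of 15 (terminal enol ether of the methyl ketone) | O=S(=O)(c1ccccc1)/C=C/[C@@]1(C)CCCC(C)(C)[C@@H]1CCC(=C)O[Si](CC)(CC)CC
F2 | step 12 | 8α-triethylsilyl ether of 16 | O=S(=O)(c1ccccc1)C[C@@H]1[C@@]2(C)CCCC(C)(C)[C@@H]2CC[C@@]1(C)O[Si](CC)(CC)CC
F3 | step 7 | N,N-dimethylamide with the carboxamide carbon on C10, trans to the side chain, C1=C2 alkene | CN(C)C(=O)[C@@]1(C)C=CCC(C)(C)[C@@H]1CCC1(C)OCCO1
F4 | step 21 | vinyl sulfone ketal 14 carrying the ring E C15 chain on C11 | C=C1CCCC(C)(C)[C@@H]1CC/C(C)=C/C/C(=C\[C@@]2(C)CCCC(C)(C)[C@@H]2CCC2(C)OCCO2)S(=O)(=O)c1ccccc1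
F5 | step 21 | keto vinyl sulfone carrying the ring E C15 chain on C11 | C=C1CCCC(C)(C)[C@@H]1CC/C(C)=C/C/C(=C\[C@@]2(C)CCCC(C)(C)[C@@H]2CCC(C)=O)S(=O)(=O)c1ccccc1
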